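**Retrosynthetic overview** (oxepine numbering: O1, C2 quaternary, C3, C4, C5=C6, C7)
1. Late disconnections: the coumarate ester (Mitsunobu), the aryl ketone (aryllithium plus Weinreb amide) and the E-allylic alcohol (cross-metathesis of a butenyl handle with methacrolein, then 1,2-reduction).
2. The CH2C(=O)Ar arm at C2 comes from one carboxyl of a geminal diester by Arndt–Eistert homologation; the (S) configuration comes from carboxylesterase desymmetrisation of that prochiral diester.
3. Key disconnection: the tetrahydrooxepine is cut at O1–C7 and C2–C3 into diethyl ketomalonate (O1=C2) and 2-cyclopropylhexa-1,5-diene, joined by a Paternò–Büchi-type [5+2] photocycloaddition with radical-clock ring expansion (three-membered to seven-membered ring).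
4. Enabling feature: the five ring carbons C7H2–C6(R)=C5H–C4H2–C3H2 between O1 and C2 are the imprint of an opened 1-substituted vinylcyclopropane (C7 and C6 are the former alkene, C5, C4 and C3 the former cyclopropane, and C5=C6 lies where the cyclopropylcarbinyl-to-homoallyl shift leaves it); C2, bonded to O1 and a carboxyl carbon, is a former ketomalonate carbonyl.
5. Ring order: the oxepine ring is the only ring made (step 3); both benzene rings are bought (hydroquinone, p-coumaric acid).

Key step: step 3

Assumption: the carboxylesterase is taken to hydrolyse the pro-S ethoxycarbonyl group of 8, giving the (R)-half-ester 9; the sense has to be confirmed on the half-ester, and the fallback to step 4 covers the other outcome.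

**Step 1**
Reactants: 1 N-methoxy-N-methylcyclopropanecarboxamide; 2 but-3-en-1-ylmagnesium bromide
Product: 3 1-cyclopropylpent-4-en-1-one
Conditions: 2 (1.2 equiv), THF, 0 °C → rt; aq. NH4Cl
Reagents that add atoms: none
Why: Weinreb ketone synthesis, in which the magnesium-chelated tetrahedral intermediate survives until work-up and so should prevent a second addition.

**Step 2**
Reactants: 3 1-cyclopropylpent-4-en-1-one
Product: 4 2-cyclopropylhexa-1,5-diene
Conditions: Ph3PCH3Br, KOtBu, THF, 0 °C → rt; pentane extraction, careful distillation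
Reagents that add atoms: methyltriphenylphosphonium bromide, C[P+](c1ccccc1)(c1ccccc1)c1ccccc1.[Br-]
Why: Wittig methylenation of a ketone with the unstabilised ylide should give the volatile 1,1-disubstituted vinylcyclopropane without touching the cyclopropane or the terminal alkene.

**Step 3**
Reactants: 4 2-cyclopropylhexa-1,5-diene; 5 diethyl ketomalonate (diethyl 2-oxopropanedioate)
Product: 8 diethyl 6-(but-3-en-1-yl)-2,3,4,7-tetrahydrooxepine-2,2-dicarboxylate, via triplet 1,4-biradical 6 (not isolated), via Z-configured 1,7-biradical 7 (not isolated)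
Conditions: freshly distilled 5 (1 equiv), 4 (3 equiv, excess recovered), degassed benzene, hν (365 nm), 40 °C
Reagents that add atoms: none
Why: Excitation of 5 and intersystem crossing give its n,π* triplet, whose electrophilic oxygen adds to the terminal CH2 of the cyclopropyl-substituted alkene of 4 to give the most stabilised triplet 1,4-biradical 6 (alkoxymalonyl radical at C2, tertiary cyclopropylcarbinyl radical at C6), and the cyclopropylcarbinyl radical opens as a radical clock to the homoallyl 1,7-biradical 7, which after spin inversion couples C3 with C2. The closest known reaction type is the Paternò–Büchi photocycloaddition of triplet ketones to vinylcyclopropanes, in which this diversion of the 1,4-biradical to 2,3,4,7-tetrahydrooxepines accompanies oxetane formation, together with the Paternò–Büchi reaction of ketomalonates with simple alkenes. The seven-membered ring is closed by intramolecular radical–radical recombination of the 1,7-biradical (a formal [5+2] photocycloaddition of C=O across the vinylcyclopropane), the O1–C7 bond being made first and the C2–C3 bond last. No stereocentre is created: C2 carries two identical ester groups and stays prochiral, and the only stereo-element, the cis C5=C6 bond, is enforced because only Z-configured 7 can reach ring closure. The step needs regioselectivity (oxygen to CH2, secured by formation of the tertiary, cyclopropyl-stabilised radical), site selectivity for the electron-rich vinylcyclopropane alkene over the monosubstituted butenyl alkene (secured by the electrophilic character of the n,π* oxygen), and ring opening in preference to oxetane closure (favoured because the oxetane would join two fully substituted carbons and because the warm temperature favours the activated ring opening). The thermal carbonyl-ene reaction of 5, which would form the wrong C–C bond at C7, needs much higher temperature or a Lewis acid and should stay silent.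

**Step 4**
Reactants: 8 diethyl 6-(but-3-en-1-yl)-2,3,4,7-tetrahydrooxepine-2,2-dicarboxylate
Product: 9 (2R)-6-(but-3-en-1-yl)-2-(ethoxycarbonyl)-2,3,4,7-tetrahydrooxepine-2-carboxylic acid
Conditions: pig liver esterase (a carboxylesterase, serine hydrolase), 0.1 M phosphate buffer pH 7.5, DMSO (10% v/v), 25 °C, pH-stat with 1 M NaOH to 1 equiv; then 1 M HCl to pH 3 at 0 °C, EtOAc
Reagents that add atoms: water, O
Why: Enzymatic desymmetrisation of a prochiral disubstituted malonate, in which the chiral active site distinguishes the two enantiotopic ester groups through the different ring arms at C2 (O1 versus C3H2) and the anionic half-ester is not hydrolysed further, should set the C2 stereocentre.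

**Step 5**
Reactants: 9 (2R)-6-(but-3-en-1-yl)-2-(ethoxycarbonyl)-2,3,4,7-tetrahydrooxepine-2-carboxylic acid
Product: 10 2-tert-butyl 2-ethyl (2S)-6-(but-3-en-1-yl)-2,3,4,7-tetrahydrooxepine-2,2-dicarboxylate
Conditions: O-tert-butyl-N,N'-diisopropylisourea (3 equiv), CH2Cl2, rt
Reagents that add atoms: O-tert-butyl-N,N'-diisopropylisourea, CC(C)NC(=NC(C)C)OC(C)(C)C
Why: Esterification by an O-alkylisourea (protonation of the isourea, then tert-butyl transfer to the carboxylate oxygen) should tolerate the hindered acid because the bond is made at oxygen, and the quaternary stereocentre cannot epimerise (the descriptor changes to S only through priorities).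

**Step 6**
Reactants: 10 2-tert-butyl 2-ethyl (2S)-6-(but-3-en-1-yl)-2,3,4,7-tetrahydrooxepine-2,2-dicarboxylate
Product: 11 (2S)-6-(but-3-en-1-yl)-2-(tert-butoxycarbonyl)-2,3,4,7-tetrahydrooxepine-2-carboxylic acid
Conditions: LiOH·H2O (1.5 equiv), THF/H2O (3:1), 0 °C → rt; 1 M HCl to pH 3 at 0 °C
Reagents that add atoms: lithium hydroxide, [Li+].[OH-]
Why: Saponification by acyl–oxygen cleavage should take the ethyl ester, activated by the α-oxygen, and leave the sterically shielded tert-butyl ester, so the two carboxyl groups exchange their roles without touching C2.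

**Step 7**
Reactants: 11 (2S)-6-(but-3-en-1-yl)-2-(tert-butoxycarbonyl)-2,3,4,7-tetrahydrooxepine-2-carboxylic acid
Product: 13 tert-butyl (2S)-6-(but-3-en-1-yl)-2-(diazoacetyl)-2,3,4,7-tetrahydrooxepine-2-carboxylate, via acid chloride 12 (not isolated)
Conditions: 1-chloro-N,N,2-trimethylprop-1-en-1-amine (1.2 equiv), CH2Cl2, 0 °C → rt; then TMSCHN2 (2.5 equiv), THF/MeCN, 0 °C → rt
Reagents that add atoms: 1-chloro-N,N,2-trimethylprop-1-en-1-amine, CC(C)=C(Cl)N(C)C (chlorine of 12); trimethylsilyldiazomethane, C[Si](C)(C)C=[N+]=[N-]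
Why: Neutral acid chloride formation with the α-chloroenamine avoids the HCl that would cleave the tert-butyl ester, and C-acylation of the silyl diazomethane with loss of the silyl group (first stage of the Arndt–Eistert homologation) should give the diazoketone.

**Step 8**
Reactants: 13 tert-butyl (2S)-6-(but-3-en-1-yl)-2-(diazoacetyl)-2,3,4,7-tetrahydrooxepine-2-carboxylate
Product: 15 tert-butyl (2S)-6-(but-3-en-1-yl)-2-{2-[methoxy(methyl)amino]-2-oxoethyl}-2,3,4,7-tetrahydrooxepine-2-carboxylate, via ketene 14 (not isolated)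
Conditions: hν (365 nm), MeNHOMe·HCl (2 equiv), Et3N (2.5 equiv), THF, 20 °C
Reagents that add atoms: N,O-dimethylhydroxylamine hydrochloride, CNOC.Cl
Why: Photochemical Wolff rearrangement moves the quaternary C2 to the carbene carbon with retention of configuration, and the ketene is trapped by the hydroxylamine to give the homologous Weinreb amide directly.

**Step 9**
Reactants: 15 tert-butyl (2S)-6-(but-3-en-1-yl)-2-{2-[methoxy(methyl)amino]-2-oxoethyl}-2,3,4,7-tetrahydrooxepine-2-carboxylate; 16 methacrolein (2-methylprop-2-enal)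
Product: 17 tert-butyl (2S)-2-{2-[methoxy(methyl)amino]-2-oxoethyl}-6-[(3E)-4-methyl-5-oxopent-3-en-1-yl]-2,3,4,7-tetrahydrooxepine-2-carboxylate
Conditions: 16 (8 equiv), second-generation Grubbs catalyst (5 mol%), CH2Cl2, 40 °C
Reagents that add atoms: none
Why: Olefin cross-metathesis of the terminal alkene with the α-substituted enal should give the conjugated trisubstituted enal as the thermodynamically preferred E isomer, while the trisubstituted ring alkene is too hindered to take part.

**Step 10**
Reactants: 17 tert-butyl (2S)-2-{2-[methoxy(methyl)amino]-2-oxoethyl}-6-[(3E)-4-methyl-5-oxopent-3-en-1-yl]-2,3,4,7-tetrahydrooxepine-2-carboxylate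
Product: 18 tert-butyl (2S)-6-[(3E)-5-hydroxy-4-methylpent-3-en-1-yl]-2-{2-[methoxy(methyl)amino]-2-oxoethyl}-2,3,4,7-tetrahydrooxepine-2-carboxylate
Conditions: NaBH4, CeCl3·7H2O, MeOH, −40 °C
Reagents that add atoms: none
Why: Luche reduction should deliver hydride 1,2 to the enal, keep the E geometry, and leave the ester and the Weinreb amide untouched.

**Step 11**
Reactants: 19 hydroquinone
Product: 20 1,4-bis(methoxymethoxy)benzene
Conditions: MOMCl (2.6 equiv), i-Pr2NEt (3 equiv), CH2Cl2, 0 °C → rt
Reagents that add atoms: chloromethyl methyl ether, COCCl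
Why: Williamson-type O-alkylation of both phenols installs acetal groups that are stable to organolithiums, direct ortho-lithiation and leave under acid.

**Step 12**
Reactants: 18 tert-butyl (2S)-6-[(3E)-5-hydroxy-4-methylpent-3-en-1-yl]-2-{2-[methoxy(methyl)amino]-2-oxoethyl}-2,3,4,7-tetrahydrooxepine-2-carboxylate; 20 1,4-bis(methoxymethoxy)benzene
Product: 22 tert-butyl (2S)-2-{2-[2,5-bis(methoxymethoxy)phenyl]-2-oxoethyl}-6-[(3E)-5-hydroxy-4-methylpent-3-en-1-yl]-2,3,4,7-tetrahydrooxepine-2-carboxylate, via aryllithium 21 (not isolated)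
Conditions: 20 (3.2 equiv), n-BuLi (3.0 equiv), THF, 0 °C → rt, 1 h; then 18, −78 → −20 °C; aq. NH4Cl
Reagents that add atoms: n-butyllithium, CCCC[Li] (lithium of 21)
Why: Directed ortho-metalation of 20 (all four ring positions are equivalent) gives the 2,5-dioxygenated aryllithium, one equivalent of which deprotonates the hydroxyl group while a further one adds to the Weinreb amide to form a stable chelate that releases the ketone on work-up (Weinreb ketone synthesis), the hindered tert-butyl ester being spared at low temperature.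

**Step 13**
Reactants: 22 tert-butyl (2S)-2-{2-[2,5-bis(methoxymethoxy)phenyl]-2-oxoethyl}-6-[(3E)-5-hydroxy-4-methylpent-3-en-1-yl]-2,3,4,7-tetrahydrooxepine-2-carboxylate; 23 p-coumaric acid ((2E)-3-(4-hydroxyphenyl)prop-2-enoic acid)
Product: 24 tert-butyl (2S)-2-{2-[2,5-bis(methoxymethoxy)phenyl]-2-oxoethyl}-6-[(3E)-5-{[(2E)-3-(4-hydroxyphenyl)prop-2-enoyl]oxy}-4-methylpent-3-en-1-yl]-2,3,4,7-tetrahydrooxepine-2-carboxylate
Conditions: 23 (1.2 equiv), PPh3 (1.3 equiv), diisopropyl azodicarboxylate (1.3 equiv, added last), THF, 0 °C → rt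
Reagents that add atoms: none
Why: Mitsunobu esterification, in which the much more acidic carboxyl group rather than the phenol is deprotonated and displaces the primary allylic alkoxyphosphonium by SN2, should give the ester with the phenol free and both E alkenes unchanged.

**Step 14**
Reactants: 24 tert-butyl (2S)-2-{2-[2,5-bis(methoxymethoxy)phenyl]-2-oxoethyl}-6-[(3E)-5-{[(2E)-3-(4-hydroxyphenyl)prop-2-enoyl]oxy}-4-methylpent-3-en-1-yl]-2,3,4,7-tetrahydrooxepine-2-carboxylate
Product: 25 (2S)-2-[2-(2,5-dihydroxyphenyl)-2-oxoethyl]-6-[(3E)-5-{[(2E)-3-(4-hydroxyphenyl)prop-2-enoyl]oxy}-4-methylpent-3-en-1-yl]-2,3,4,7-tetrahydrooxepine-2-carboxylic acid (target)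
Conditions: TFA/CH2Cl2 (1:4), H2O (5 equiv), 0 °C → rt; toluene co-evaporation, reversed-phase chromatography
Reagents that add atoms: none
Why: Acidolysis should remove the tert-butyl ester by alkyl–oxygen cleavage (loss of 2-methylpropene) and hydrolyse both aryl methoxymethyl acetals, while the two trisubstituted alkenes (each deactivated by an allylic oxygen), the primary allylic ester and the non-epimerisable quaternary C2 should survive.

**Compound list**
1 | N-methoxy-N-methylcyclopropanecarboxamide | CON(C)C(=O)C1CC1 | starting material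
2 | but-3-en-1-ylmagnesium bromide | C=CCC[Mg]Br | starting material
3 | 1-cyclopropylpent-4-en-1-one | C=CCCC(=O)C1CC1 | intermediate
4 | 2-cyclopropylhexa-1,5-diene | C=CCCC(=C)C1CC1 | intermediate
5 | diethyl ketomalonate (diethyl 2-oxopropanedioate) | CCOC(=O)C(=O)C(=O)OCC | starting material
6 | triplet 1,4-biradical (O–CH2 bond formed; radical centres at the malonate carbon and at the cyclopropyl-bearing carbon) | CCOC(=O)[C](OC[C](CCC=C)C1CC1)C(=O)OCC | intermediate
7 | Z-configured 1,7-biradical (cyclopropane opened; radical centres at the malonate carbon and at the terminal CH2) | CCOC(=O)[C](OC/C(CCC=C)=C\C[CH2])C(=O)OCC | intermediate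
8 | diethyl 6-(but-3-en-1-yl)-2,3,4,7-tetrahydrooxepine-2,2-dicarboxylate | CCOC(=O)C1(C(=O)OCC)CCC=C(CCC=C)CO1 | intermediate
9 | (2R)-6-(but-3-en-1-yl)-2-(ethoxycarbonyl)-2,3,4,7-tetrahydrooxepine-2-carboxylic acid | C=CCCC1=CCC[C@](C(=O)OCC)(C(=O)O)OC1 | intermediate
10 | 2-tert-butyl 2-ethyl (2S)-6-(but-3-en-1-yl)-2,3,4,7-tetrahydrooxepine-2,2-dicarboxylate | C=CCCC1=CCC[C@](C(=O)OCC)(C(=O)OC(C)(C)C)OC1 | intermediate
11 | (2S)-6-(but-3-en-1-yl)-2-(tert-butoxycarbonyl)-2,3,4,7-tetrahydrooxepine-2-carboxylic acid | C=CCCC1=CCC[C@](C(=O)O)(C(=O)OC(C)(C)C)OC1 | intermediate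
12 | tert-butyl (2R)-6-(but-3-en-1-yl)-2-(chlorocarbonyl)-2,3,4,7-tetrahydrooxepine-2-carboxylate (acid chloride) | C=CCCC1=CCC[C@](C(=O)Cl)(C(=O)OC(C)(C)C)OC1 | intermediate
13 | tert-butyl (2S)-6-(but-3-en-1-yl)-2-(diazoacetyl)-2,3,4,7-tetrahydrooxepine-2-carboxylate | C=CCCC1=CCC[C@](C(=O)C=[N+]=[N-])(C(=O)OC(C)(C)C)OC1 | intermediate
14 | tert-butyl (2S)-6-(but-3-en-1-yl)-2-(2-oxoethenyl)-2,3,4,7-tetrahydrooxepine-2-carboxylate (ketene) | C=CCCC1=CCC[C@](C=C=O)(C(=O)OC(C)(C)C)OC1 | intermediate
15 | tert-butyl (2S)-6-(but-3-en-1-yl)-2-{2-[methoxy(methyl)amino]-2-oxoethyl}-2,3,4,7-tetrahydrooxepine-2-carboxylate | C=CCCC1=CCC[C@](CC(=O)N(C)OC)(C(=O)OC(C)(C)C)OC1 | intermediate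
16 | methacrolein (2-methylprop-2-enal) | CC(=C)C=O | starting material
17 | tert-butyl (2S)-2-{2-[methoxy(methyl)amino]-2-oxoethyl}-6-[(3E)-4-methyl-5-oxopent-3-en-1-yl]-2,3,4,7-tetrahydrooxepine-2-carboxylate | C/C(=C\CCC1=CCC[C@](CC(=O)N(C)OC)(C(=O)OC(C)(C)C)OC1)C=O | intermediate
18 | tert-butyl (2S)-6-[(3E)-5-hydroxy-4-methylpent-3-en-1-yl]-2-{2-[methoxy(methyl)amino]-2-oxoethyl}-2,3,4,7-tetrahydrooxepine-2-carboxylate | C/C(=C\CCC1=CCC[C@](CC(=O)N(C)OC)(C(=O)OC(C)(C)C)OC1)CO | intermediate
19 | hydroquinone | Oc1ccc(O)cc1 | starting material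
20 | 1,4-bis(methoxymethoxy)benzene | COCOc1ccc(OCOC)cc1 | intermediate
21 | [2,5-bis(methoxymethoxy)phenyl]lithium | [Li]c1cc(OCOC)ccc1OCOC | intermediate
22 | tert-butyl (2S)-2-{2-[2,5-bis(methoxymethoxy)phenyl]-2-oxoethyl}-6-[(3E)-5-hydroxy-4-methylpent-3-en-1-yl]-2,3,4,7-tetrahydrooxepine-2-carboxylate | C/C(=C\CCC1=CCC[C@](CC(=O)c2cc(OCOC)ccc2OCOC)(C(=O)OC(C)(C)C)OC1)CO | intermediate
23 | p-coumaric acid ((2E)-3-(4-hydroxyphenyl)prop-2-enoic acid) | OC(=O)/C=C/c1ccc(O)cc1 | starting material
24 | tert-butyl (2S)-2-{2-[2,5-bis(methoxymethoxy)phenyl]-2-oxoethyl}-6-[(3E)-5-{[(2E)-3-(4-hydroxyphenyl)prop-2-enoyl]oxy}-4-methylpent-3-en-1-yl]-2,3,4,7-tetrahydrooxepine-2-carboxylate | C/C(=C\CCC1=CCC[C@](CC(=O)c2cc(OCOC)ccc2OCOC)(C(=O)OC(C)(C)C)OC1)COC(=O)/C=C/c1ccc(O)cc1 | intermediate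
25 | (2S)-2-[2-(2,5-dihydroxyphenyl)-2-oxoethyl]-6-[(3E)-5-{[(2E)-3-(4-hydroxyphenyl)prop-2-enoyl]oxy}-4-methylpent-3-en-1-yl]-2,3,4,7-tetrahydrooxepine-2-carboxylic acid | C/C(=C\CCC1=CCC[C@](CC(=O)c2cc(O)ccc2O)(C(=O)O)OC1)COC(=O)/C=C/c1ccc(O)cc1 | target

Total step count: 14. Longest linear sequence: 13 steps (steps 1 to 10 and 12 to 14; step 11 is a one-step side branch).

**Steps most likely to fail**

1. Step 3. The 1,4-biradical may collapse to the oxetane before the cyclopropane opens. It may also open to the E-configured homoallyl radical, which cannot close and is lost by fragmentation or hydrogen transfer. The excited keto group may abstract allylic hydrogen.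
Fallback (sets out from 5 and 2, comes back at 8): addition of 2 to the keto carbonyl of 5 (THF, −78 °C) should give diethyl 2-(but-3-en-1-yl)-2-hydroxypropanedioate F1. O-Alkylation of its sodium alkoxide (NaH, DMF, 0 °C) with 2,3-dibromoprop-1-ene should give diethyl 2-[(2-bromoprop-2-en-1-yl)oxy]-2-(but-3-en-1-yl)propanedioate F2. Negishi coupling of the vinyl bromide (PdCl2(dppf), THF, 50 °C) with but-3-en-1-ylzinc bromide F3, made from 2 and ZnBr2, should give diethyl 2-(but-3-en-1-yl)-2-[(2-methylidenehex-5-en-1-yl)oxy]propanedioate F4. Ring-closing metathesis (second-generation Grubbs catalyst, CH2Cl2, 40 °C, high dilution) between the 1,1-disubstituted alkene and the butenyl group on the malonate carbon should close the seven-membered ring and return 8.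

2. Step 4. The enzyme may hydrolyse the pro-R instead of the pro-S ester group, or discriminate poorly between the two.
Fallback (sets out from 8, comes back at 9): chemical monosaponification (KOH, 1 equiv, EtOH/H2O, 0 °C) should give racemic 6-(but-3-en-1-yl)-2-(ethoxycarbonyl)-2,3,4,7-tetrahydrooxepine-2-carboxylic acid F5. Classical resolution follows, by crystallisation of 1-phenylethan-1-aminium (2R)-6-(but-3-en-1-yl)-2-(ethoxycarbonyl)-2,3,4,7-tetrahydrooxepine-2-carboxylate F6; the enantiomer of the amine is chosen so that it gives the less soluble salt of the (R)-acid. Release with cold 1 M HCl returns 9.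

3. Step 14. During the protic global deprotection the liberated methoxymethyl and tert-butyl cations may alkylate the phenolic rings, the allylic ester may ionise, and acid may add to the trisubstituted alkenes.
Fallback (sets out from 24, comes back at 25): protic acidolysis is replaced by silyl transfer under buffered aprotic conditions (TMSOTf, 2,2'-bipyridyl, CH2Cl2, 0 °C → rt). This converts aryl methoxymethyl ethers into aryl silyl ethers and the tert-butyl ester into a silyl ester, and should give trimethylsilyl (2S)-2-{2-[2,5-bis(trimethylsilyloxy)phenyl]-2-oxoethyl}-6-[(3E)-4-methyl-5-{[(2E)-3-(4-trimethylsilyloxyphenyl)prop-2-enoyl]oxy}pent-3-en-1-yl]-2,3,4,7-tetrahydrooxepine-2-carboxylate F7. A separate neutral hydrolysis (THF/H2O, rt) then returns 25.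

**Further compounds**
F1 | step 3 | diethyl 2-(but-3-en-1-yl)-2-hydroxypropanedioate | CCOC(=O)C(O)(CCC=C)C(=O)OCC
F2 | step 3 | diethyl 2-[(2-bromoprop-2-en-1-yl)oxy]-2-(but-3-en-1-yl)propanedioate | CCOC(=O)C(CCC=C)(OCC(Br)=C)C(=O)OCC
F3 | step 3 | but-3-en-1-ylzinc bromide | C=CCC[Zn]Br
F4 | step 3 | diethyl 2-(but-3-en-1-yl)-2-[(2-methylidenehex-5-en-1-yl)oxy]propanedioate | CCOC(=O)C(CCC=C)(OCC(=C)CCC=C)C(=O)OCC
F5 | step 4 | racemic 6-(but-3-en-1-yl)-2-(ethoxycarbonyl)-2,3,4,7-tetrahydrooxepine-2-carboxylic acid | C=CCCC1=CCCC(C(=O)OCC)(C(=O)O)OC1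
F6 | step 4 | 1-phenylethan-1-aminium (2R)-6-(but-3-en-1-yl)-2-(ethoxycarbonyl)-2,3,4,7-tetrahydrooxepine-2-carboxylate (amine stereochemistry not shown) | C=CCCC1=CCC[C@](C(=O)OCC)(C(=O)[O-])OC1.CC([NH3+])c1ccccc1
F7 | step 14 | trimethylsilyl (2S)-2-{2-[2,5-bis(trimethylsilyloxy)phenyl]-2-oxoethyl}-6-[(3E)-4-methyl-5-{[(2E)-3-(4-trimethylsilyloxyphenyl)prop-2-enoyl]oxy}pent-3-en-1-yl]-2,3,4,7-tetrahydrooxepine-2-carboxylate | C/C(=C\CCC1=CCC[C@](CC(=O)c2cc(O[Si](C)(C)C)ccc2O[Si](C)(C)C)(C(=O)O[Si](C)(C)C)OC1)COC(=O)/C=C/c1ccc(O[Si](C)(C)C)cc1
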